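**Retrosynthetic overview**
- Feature: in ring A of the middle epicatechin unit, O5 sits on C5. The ortho carbons of C5 are C6–H and the quaternary C4a, and C8 lies para. A three-atom acyl chain hung on O5 can therefore close only on C6, the carbon that carries the top unit in the 4β→6 bond.
- Late disconnections: the 18 benzyl ethers (hydrogenolysis), the middle C4–bottom C8 bond (Friedel–Crafts reaction of a 4-alkoxy dimer with tetra-O-benzylcatechin), and both gallate esters.
- Top ring C is taken apart at C2–H/C3–O (flav-2-ene epoxide, hydride), O1–C2 (phenol on an aryl ketone), C2–ring B (aryllithium on a Weinreb amide) and C4–H (CuH). This leads back to a coumarin fused to O5/C6 whose C=O, CH and C(aryl) are top C2, C3 and C4.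
- The coumarin comes from the 5-O-arylpropiolate of protected epicatechin by gold hydroarylation (middle C6–top C4). O5 is singled out beforehand through a transient C4 ketone that directs removal of the peri benzyl group.
- Ring order: temporary lactone (closed in step 12, opened in step 14), top ring C (step 18), transient oxirane (step 19). All other rings are bought.

Key step: step 12

Convention: top, middle and bottom are the upper, central and terminal flavan units. Flavan numbering is used, and β is the face opposite to ring B of the unit concerned.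
Assumption: (R)-DTBM-SEGPHOS is taken to send hydride to the required face in step 13. Both antipodes are sold, so the other one is used if a trial run shows the opposite sense. 3,4,5-Tris(benzyloxy)benzoic acid is treated as purchasable.

Step 1
Reactants: 1 (−)-epicatechin
Product: 2 5,7,3',4'-tetra-O-benzyl-(−)-epicatechin (2R,3R, 3-OH free)
Conditions: BnBr (4.4 equiv), K2CO3, DMF, 0 °C to rt
Reagents that add atoms: benzyl bromide, BrCc1ccccc1
Why: Williamson ether synthesis in which carbonate deprotonates only the four phenols, so the secondary 3-OH stays free and C2 and C3 are untouched.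

Step 2
Reactants: 2 5,7,3',4'-tetra-O-benzyl-(−)-epicatechin
Product: 3 3-O-TBS-5,7,3',4'-tetra-O-benzylepicatechin
Conditions: TBSCl, imidazole, DMF, 40 °C
Reagents that add atoms: tert-butyldimethylsilyl chloride, CC(C)(C)[Si](C)(C)Cl
Why: Imidazole-promoted silylation of the only free hydroxyl gives an ether that withstands oxidants, organometallics and mild acid and is removed by fluoride when the gallate is due.

Step 3
Reactants: 3 3-O-TBS-5,7,3',4'-tetra-O-benzylepicatechin
Product: 4 4β-hydroxy-3-O-TBS-5,7,3',4'-tetra-O-benzylepicatechin (4-OH trans to 3-OTBS)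
Conditions: DDQ (1.5 equiv), wet CH2Cl2, rt
Reagents that add atoms: water, O
Why: Benzylic oxidation by hydride transfer to DDQ removes the pseudo-axial C4–H, the cation is stabilised by O5, O7 and O1, and water should add anti to the axial 3-OTBS group (this centre is erased in step 4).

Step 4
Reactants: 4 4β-hydroxy-3-O-TBS-5,7,3',4'-tetra-O-benzylepicatechin
Product: 5 3-O-TBS-5,7,3',4'-tetra-O-benzyl-4-oxoepicatechin (2,3-cis flavan-4-one)
Conditions: Pr4N[RuO4] (5 mol %), NMO, 4 Å MS, CH2Cl2, rt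
Reagents that add atoms: none
Why: Ley–Griffith oxidation turns the benzylic alcohol into the ketone under neutral conditions that should not enolise the 2,3-cis α-silyloxy ketone.

Step 5
Reactants: 5 3-O-TBS-5,7,3',4'-tetra-O-benzyl-4-oxoepicatechin
Product: 6 5-hydroxy-3-O-TBS-7,3',4'-tri-O-benzyl-4-oxoepicatechin
Conditions: BCl3 (1.1 equiv), CH2Cl2, −78 °C; then H2O
Reagents that add atoms: none
Why: Chelation-directed aryl ether cleavage, in which boron is held between the C4 carbonyl and the peri O5 so that chloride removes only that benzyl group, while the low temperature protects the silyl ether and the cis stereocentres.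

Step 6
Reactants: 6 5-hydroxy-3-O-TBS-7,3',4'-tri-O-benzyl-4-oxoepicatechin
Product: 9 3-O-TBS-7,3',4'-tri-O-benzylepicatechin (5-OH free), via aryl ethyl carbonate 7 (not isolated), via ortho-quinone methide 8 (not isolated)
Conditions: ClCO2Et, Et3N, THF, 0 °C; then NaBH4, H2O, 0 °C to rt
Reagents that add atoms: none
Why: Ortho-hydroxyl-assisted deoxygenation of an aryl ketone, in which borohydride reduces the ketone, the carbonate migrates to the new alkoxide and leaves, and a second hydride adds to C4 of the quinone methide, giving the CH2 phenol without touching C2 or C3.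

Step 7
Reactants: 10 2,4,6-trihydroxybenzaldehyde
Product: 11 2,4-bis(benzyloxy)-6-hydroxybenzaldehyde
Conditions: BnBr (2.1 equiv), K2CO3, DMF, rt
Reagents that add atoms: benzyl bromide, BrCc1ccccc1
Why: Williamson ether synthesis that stops after the 4-OH and one ortho OH, because the last ortho OH is locked in a hydrogen bond to the formyl oxygen.

Step 8
Reactants: 11 2,4-bis(benzyloxy)-6-hydroxybenzaldehyde
Product: 12 2,4-bis(benzyloxy)-6-(methoxymethoxy)benzaldehyde
Conditions: MOMCl, i-Pr2NEt, CH2Cl2, 0 °C to rt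
Reagents that add atoms: chloromethyl methyl ether, COCCl
Why: O-alkylation of the chelated phenol with the highly reactive chloromethyl ether marks the oxygen that will become O1 of the top unit with an acid-labile acetal orthogonal to benzyl.

Step 9
Reactants: 12 2,4-bis(benzyloxy)-6-(methoxymethoxy)benzaldehyde
Product: 13 1-ethynyl-2,4-bis(benzyloxy)-6-(methoxymethoxy)benzene
Conditions: dimethyl (1-diazo-2-oxopropyl)phosphonate, K2CO3, MeOH–THF, rt
Reagents that add atoms: dimethyl (1-diazo-2-oxopropyl)phosphonate, CC(=O)C(=[N+]=[N-])P(=O)(OC)OC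
Why: Ohira–Bestmann homologation converts the aryl aldehyde into the terminal alkyne under basic conditions that leave the MOM acetal and the benzyl ethers alone.

Step 10
Reactants: 13 1-ethynyl-2,4-bis(benzyloxy)-6-(methoxymethoxy)benzene
Product: 15 3-[2,4-bis(benzyloxy)-6-(methoxymethoxy)phenyl]propiolic acid, via lithium acetylide 14 (not isolated)
Conditions: n-BuLi, THF, −78 °C; CO2; cold 1 M HCl to pH 3
Reagents that add atoms: carbon dioxide, O=C=O
Why: Deprotonation of the terminal alkyne and carboxylation of the lithium acetylide; the acid is kept cold and used at once because electron-rich arylpropiolic acids decarboxylate easily.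

Step 11
Reactants: 9 3-O-TBS-7,3',4'-tri-O-benzylepicatechin (5-OH free); 15 3-[2,4-bis(benzyloxy)-6-(methoxymethoxy)phenyl]propiolic acid
Product: 16 3-O-TBS-7,3',4'-tri-O-benzylepicatechin 5-O-{3-[2,4-bis(benzyloxy)-6-(methoxymethoxy)phenyl]propiolate}
Conditions: DCC, DMAP (cat.), CH2Cl2, 0 °C to rt
Reagents that add atoms: none
Why: Steglich esterification, the standard way to aryl 3-arylpropiolates, can occur only at O5 because this is the sole free hydroxyl of 9.

Step 12
Reactants: 16 3-O-TBS-7,3',4'-tri-O-benzylepicatechin 5-O-{3-[2,4-bis(benzyloxy)-6-(methoxymethoxy)phenyl]propiolate}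
Product: 17 4-arylcoumarin fused to O5 and C6 of the protected epicatechin (top ring A on the future top C4)
Conditions: AuCl(PPh3) (5 mol %), AgOTf (5 mol %), 4 Å MS, CH2Cl2, rt, dark
Reagents that add atoms: none
Why: Cationic monovalent gold binds the alkyne, whose polarisation by the ester acceptor and the trialkoxyphenyl donor places the electrophilic site on the aryl-bearing carbon; C6 of the middle ring A attacks it in a Friedel–Crafts manner, the Wheland intermediate rearomatises, and protodeauration of the vinylgold species releases the coumarin and the catalyst. The closest known reaction type is the gold-, platinum- or palladium-catalysed intramolecular hydroarylation of aryl 3-arylpropiolates to 4-arylcoumarins, which works best on alkoxy-rich phenol esters such as this one, where C6 is ortho to O7 and para to O1. The one ring closed, the six-membered lactone O5–C(=O)–CH=C(Ar)–C6–C5, forms in the 6-endo-dig mode, whereas the 5-exo alternative would build charge next to the ester carbonyl and is electronically mismatched. No stereocentre is created, C2 and C3 of the middle unit are spectators, and the hindered aryl–coumarin axis may give two slowly interconverting rotamers that converge once C4 becomes tetrahedral in step 13. The selectivity needed is C6 against C8, and the tether from O5 secures it because the only ortho partners of C5 are C6–H and the quaternary C4a, with C8 para and out of reach. The ortho OMOM and OBn oxygens of the top ring A should not compete, since they could reach only the alkyne carbon next to the carbonyl (5-endo), which carries no positive character.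

Step 13
Reactants: 17 4-arylcoumarin fused to O5 and C6 of the protected epicatechin
Product: 18 (4R)-4-aryl-3,4-dihydrocoumarin (new methine = top C4, configured for the 4β→6 bond)
Conditions: Cu(OAc)2·H2O (5 mol %), (R)-DTBM-SEGPHOS (5.5 mol %), (EtO)2MeSiH (1.2 equiv), t-BuOH (1.2 equiv), toluene, 0 °C to rt
Reagents that add atoms: none
Why: Asymmetric copper hydride conjugate reduction of a 4-arylcoumarin, in which the ligated monovalent copper hydride delivers H to C4 on the face chosen by the bisphosphine (the middle-unit stereocentres are too remote to interfere), t-BuOH protonates the copper enolate, and the silane is kept near one equivalent so that the lactone is not reduced further.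

Step 14
Reactants: 18 (4R)-4-aryl-3,4-dihydrocoumarin
Product: 19 N-methoxy-N-methyl-3,3-diarylpropanamide with free middle 5-OH (methine unchanged)
Conditions: MeNH(OMe)·HCl, i-PrMgCl, THF, −20 to 0 °C; aq. NH4Cl
Reagents that add atoms: N,O-dimethylhydroxylamine hydrochloride, CNOC.Cl
Why: Aminolysis of the activated aryl ester by the chloromagnesium amide (Weinreb amide formation) opens the temporary lactone, releases O5 and leaves the non-acidic diarylmethine centre untouched.

Step 15
Reactants: 19 N-methoxy-N-methyl-3,3-diarylpropanamide with free middle 5-OH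
Product: 20 the 5-O-benzyl ether of 19
Conditions: BnBr, K2CO3, Bu4NI (cat.), DMF, rt to 40 °C
Reagents that add atoms: benzyl bromide, BrCc1ccccc1
Why: Williamson ether synthesis caps O5 so that it cannot relactonise or later compete with the top ring A oxygen for the ketone.

Step 16
Reactants: 21 4-bromocatechol
Product: 22 4-bromo-1,2-bis(benzyloxy)benzene
Conditions: BnBr (2.2 equiv), K2CO3, DMF, rt
Reagents that add atoms: benzyl bromide, BrCc1ccccc1
Why: Williamson ether synthesis on both catechol hydroxyls gives the ring B donor in the same protecting scheme as the rest of the molecule.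

Step 17
Reactants: 20 the 5-O-benzyl Weinreb amide; 22 4-bromo-1,2-bis(benzyloxy)benzene
Product: 24 1-[3,4-bis(benzyloxy)phenyl]-3,3-diarylpropan-1-one (top C2 carbonyl, C3 methylene, C4 methine), via aryllithium 23 (not isolated)
Conditions: 22, n-BuLi, THF, −78 °C; then 20, −78 to −40 °C; AcOH
Reagents that add atoms: none
Why: Weinreb ketone synthesis, in which bromine–lithium exchange gives the aryllithium and the chelated tetrahedral adduct blocks a second addition until the quench.

Step 18
Reactants: 24 1-[3,4-bis(benzyloxy)phenyl]-3,3-diarylpropan-1-one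
Product: 26 4-aryl-flav-2-ene (5,7,3',4'-tetra-O-benzylflav-2-ene carrying at C4 the C6 of 3-O-TBS-5,7,3',4'-tetra-O-benzylepicatechin), via phenol ketone 25 (not isolated)
Conditions: PPTS (0.3 equiv), MeOH–toluene, 60 °C; then toluene, 4 Å MS, 80 °C
Reagents that add atoms: none
Why: Transacetalisation removes the phenolic MOM group as dimethoxymethane, and the only free phenol then adds to the aryl ketone and loses water (cyclodehydration to a 2-aryl-4H-chromene), closing top ring C on the top ring A oxygen; any partial loss of the TBS group would be harmless since it is removed in step 20.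

Step 19
Reactants: 26 4-aryl-flav-2-ene
Product: 28 5,7,3',4'-tetra-O-benzylepicatechin-(4β→6)-3-O-TBS-5,7,3',4'-tetra-O-benzylepicatechin (top 3-OH free), via 2,3-epoxide 27 (not isolated)
Conditions: DMDO (acetone-free, CH2Cl2), −78 to −40 °C; volatiles removed cold; LiBHEt3, THF, −78 to 0 °C; H2O
Reagents that add atoms: dimethyldioxirane, CC1(C)OO1
Why: Epoxidation of a cyclic enol ether followed by reductive opening, in which DMDO should attack C2=C3 anti to the pseudo-axial middle-unit aryl group on C4 (sets C3–O trans to C4) and hydride should open the oxirane at the benzylic acetal carbon C2 with inversion (H-2 trans and ring B cis to O3), giving the 2,3-cis-3,4-trans array.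

Step 20
Reactants: 28 top-3-OH, middle-3-OTBS dimer
Product: 29 octa-O-benzyl-epicatechin-(4β→6)-epicatechin (octa-O-benzylprocyanidin B5, both 3-OH free)
Conditions: Bu4NF, THF, rt
Reagents that add atoms: none
Why: Fluoride-induced desilylation frees the middle 3-OH without affecting the benzyl ethers or any stereocentre.

Step 21
Reactants: 29 octa-O-benzyl-epicatechin-(4β→6)-epicatechin
Product: 30 the 4β-(2-ethoxyethoxy) derivative of 29 at C4 of the lower (middle) unit
Conditions: DDQ (1.5 equiv), EtOCH2CH2OH (5 equiv), CH2Cl2, rt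
Reagents that add atoms: 2-ethoxyethanol, CCOCCO
Why: Benzylic oxidation by hydride transfer to DDQ is expected at the lower C4 because only there is a pseudo-axial C–H aligned with a trialkoxy ring A (the upper C4–H is pseudo-equatorial to its own ring A and held in the plane of the di-ortho-substituted middle ring by allylic strain), and the alcohol should add anti to the axial 3-OH.

Step 22
Reactants: 30 4β-(2-ethoxyethoxy) dimer diol; 31 3,4,5-tris(benzyloxy)benzoic acid
Product: 32 3,3''-bis-O-[3,4,5-tris(benzyloxy)benzoyl] derivative of 30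
Conditions: 31 (3 equiv), DCC, DMAP, CH2Cl2, rt
Reagents that add atoms: none
Why: Double Steglich esterification of the two axial 3-hydroxyls, a reaction known on benzylated procyanidin dimers, runs under neutral conditions that spare the acid-labile C4 ether.

Step 23
Reactants: 33 (+)-catechin
Product: 34 5,7,3',4'-tetra-O-benzyl-(+)-catechin (2R,3S, 3-OH free)
Conditions: BnBr (4.4 equiv), K2CO3, DMF, 0 °C to rt
Reagents that add atoms: benzyl bromide, BrCc1ccccc1
Why: Williamson ether synthesis on the four phenols gives the standard C8 nucleophile and keeps the 3-OH that stays free in the target.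

Step 24
Reactants: 32 digalloylated 4-alkoxy dimer; 34 5,7,3',4'-tetra-O-benzyl-(+)-catechin
Product: 35 octadeca-O-benzyl ether of the target trimer
Conditions: 34 (4 equiv), TMSOTf (0.2 equiv), CH2Cl2, −78 °C
Reagents that add atoms: none
Why: Lewis-acid Friedel–Crafts interflavan coupling, in which TMSOTf ionises the C4 ether and the excess nucleophile attacks through its more reactive C8 on the β face, anti to the axial 3-O-galloyl group whose carbonyl shields the α face, which sets middle C4 and suppresses self-condensation.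

Step 25
Reactants: 35 octadeca-O-benzyl ether of the target trimer
Product: 36 CNP0112921.1
Conditions: H2 (1 atm), Pd(OH)2/C, THF–MeOH–H2O, rt
Reagents that add atoms: none
Why: Global hydrogenolysis of the eighteen benzyl ethers under neutral conditions leaves the gallate esters, the interflavan bonds and all eight stereocentres intact, as is usual for galloylated procyanidins.

**Compound list**
1 | (−)-epicatechin | Oc1cc(O)c2c(c1)O[C@H](c1ccc(O)c(O)c1)[C@H](O)C2 | starting material
2 | 5,7,3',4'-tetra-O-benzyl-(−)-epicatechin | c1c(OCc9ccccc9)cc2c(c1OCc9ccccc9)C[C@@H](O)[C@@H](c1ccc(OCc9ccccc9)c(OCc9ccccc9)c1)O2 | intermediate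
3 | 3-O-TBS-5,7,3',4'-tetra-O-benzylepicatechin | c1c(OCc9ccccc9)cc2c(c1OCc9ccccc9)C[C@@H](O[Si](C)(C)C(C)(C)C)[C@@H](c1ccc(OCc9ccccc9)c(OCc9ccccc9)c1)O2 | intermediate
4 | 4β-hydroxy-3-O-TBS-5,7,3',4'-tetra-O-benzylepicatechin | c1c(OCc9ccccc9)cc2c(c1OCc9ccccc9)[C@H](O)[C@@H](O[Si](C)(C)C(C)(C)C)[C@@H](c1ccc(OCc9ccccc9)c(OCc9ccccc9)c1)O2 | intermediate
5 | 3-O-TBS-5,7,3',4'-tetra-O-benzyl-4-oxoepicatechin | c1c(OCc9ccccc9)cc2c(c1OCc9ccccc9)C(=O)[C@@H](O[Si](C)(C)C(C)(C)C)[C@@H](c1ccc(OCc9ccccc9)c(OCc9ccccc9)c1)O2 | intermediate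
6 | 5-hydroxy-3-O-TBS-7,3',4'-tri-O-benzyl-4-oxoepicatechin | c1c(OCc9ccccc9)cc2c(c1O)C(=O)[C@@H](O[Si](C)(C)C(C)(C)C)[C@@H](c1ccc(OCc9ccccc9)c(OCc9ccccc9)c1)O2 | intermediate
7 | 5-O-ethoxycarbonyl derivative of 6 (not isolated) | c1c(OCc9ccccc9)cc2c(c1OC(=O)OCC)C(=O)[C@@H](O[Si](C)(C)C(C)(C)C)[C@@H](c1ccc(OCc9ccccc9)c(OCc9ccccc9)c1)O2 | intermediate
8 | ortho-quinone methide (C5=O, C4a=C4) (not isolated) | O=C1C=C(OCc9ccccc9)C=C2O[C@H](c3ccc(OCc9ccccc9)c(OCc9ccccc9)c3)[C@H](O[Si](C)(C)C(C)(C)C)C=C12 | intermediate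
9 | 3-O-TBS-7,3',4'-tri-O-benzylepicatechin (5-OH free) | c1c(OCc9ccccc9)cc2c(c1O)C[C@@H](O[Si](C)(C)C(C)(C)C)[C@@H](c1ccc(OCc9ccccc9)c(OCc9ccccc9)c1)O2 | intermediate
10 | 2,4,6-trihydroxybenzaldehyde | O=Cc1c(O)cc(O)cc1O | starting material
11 | 2,4-bis(benzyloxy)-6-hydroxybenzaldehyde | O=Cc1c(O)cc(OCc9ccccc9)cc1OCc9ccccc9 | intermediate
12 | 2,4-bis(benzyloxy)-6-(methoxymethoxy)benzaldehyde | O=Cc1c(OCOC)cc(OCc9ccccc9)cc1OCc9ccccc9 | intermediate
13 | 1-ethynyl-2,4-bis(benzyloxy)-6-(methoxymethoxy)benzene | C#Cc1c(OCOC)cc(OCc9ccccc9)cc1OCc9ccccc9 | intermediate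
14 | lithium acetylide of 13 (not isolated) | [Li]C#Cc1c(OCOC)cc(OCc9ccccc9)cc1OCc9ccccc9 | intermediate
15 | 3-[2,4-bis(benzyloxy)-6-(methoxymethoxy)phenyl]propiolic acid | OC(=O)C#Cc1c(OCOC)cc(OCc9ccccc9)cc1OCc9ccccc9 | intermediate
16 | epicatechin 5-O-arylpropiolate (key-step precursor) | c1c(OCc9ccccc9)cc2c(c1OC(=O)C#Cc1c(OCOC)cc(OCc9ccccc9)cc1OCc9ccccc9)C[C@@H](O[Si](C)(C)C(C)(C)C)[C@@H](c1ccc(OCc9ccccc9)c(OCc9ccccc9)c1)O2 | intermediate
17 | 4-arylcoumarin fused to O5/C6 (key-step product; rotamers about the aryl axis possible) | O=C1C=C(c2c(OCOC)cc(OCc9ccccc9)cc2OCc9ccccc9)c2c(OCc9ccccc9)cc3c(c2O1)C[C@@H](O[Si](C)(C)C(C)(C)C)[C@@H](c2ccc(OCc9ccccc9)c(OCc9ccccc9)c2)O3 | intermediate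
18 | (4R)-4-aryl-3,4-dihydrocoumarin | O=C1C[C@H](c2c(OCOC)cc(OCc9ccccc9)cc2OCc9ccccc9)c2c(OCc9ccccc9)cc3c(c2O1)C[C@@H](O[Si](C)(C)C(C)(C)C)[C@@H](c2ccc(OCc9ccccc9)c(OCc9ccccc9)c2)O3 | intermediate
19 | Weinreb amide with free middle 5-OH | CON(C)C(=O)C[C@H](c1c(OCOC)cc(OCc9ccccc9)cc1OCc9ccccc9)c1c(OCc9ccccc9)cc2c(c1O)C[C@@H](O[Si](C)(C)C(C)(C)C)[C@@H](c1ccc(OCc9ccccc9)c(OCc9ccccc9)c1)O2 | intermediate
20 | Weinreb amide, middle 5-O-benzyl | CON(C)C(=O)C[C@H](c1c(OCOC)cc(OCc9ccccc9)cc1OCc9ccccc9)c1c(OCc9ccccc9)cc2c(c1OCc9ccccc9)C[C@@H](O[Si](C)(C)C(C)(C)C)[C@@H](c1ccc(OCc9ccccc9)c(OCc9ccccc9)c1)O2 | intermediate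
21 | 4-bromocatechol | Oc1ccc(Br)cc1O | starting material
22 | 4-bromo-1,2-bis(benzyloxy)benzene | Brc1ccc(OCc9ccccc9)c(OCc9ccccc9)c1 | intermediate
23 | 3,4-bis(benzyloxy)phenyllithium (not isolated) | [Li]c1ccc(OCc9ccccc9)c(OCc9ccccc9)c1 | intermediate
24 | ring B aryl ketone (MOM on top ring A) | O=C(c1ccc(OCc9ccccc9)c(OCc9ccccc9)c1)C[C@H](c1c(OCOC)cc(OCc9ccccc9)cc1OCc9ccccc9)c1c(OCc9ccccc9)cc2c(c1OCc9ccccc9)C[C@@H](O[Si](C)(C)C(C)(C)C)[C@@H](c1ccc(OCc9ccccc9)c(OCc9ccccc9)c1)O2 | intermediate
25 | phenol ketone after MOM loss (not isolated) | O=C(c1ccc(OCc9ccccc9)c(OCc9ccccc9)c1)C[C@H](c1c(O)cc(OCc9ccccc9)cc1OCc9ccccc9)c1c(OCc9ccccc9)cc2c(c1OCc9ccccc9)C[C@@H](O[Si](C)(C)C(C)(C)C)[C@@H](c1ccc(OCc9ccccc9)c(OCc9ccccc9)c1)O2 | intermediate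
26 | 4-aryl-flav-2-ene | C1(c2ccc(OCc9ccccc9)c(OCc9ccccc9)c2)=C[C@@H](c2c(OCc9ccccc9)cc3c(c2OCc9ccccc9)C[C@@H](O[Si](C)(C)C(C)(C)C)[C@@H](c2ccc(OCc9ccccc9)c(OCc9ccccc9)c2)O3)c2c(OCc9ccccc9)cc(OCc9ccccc9)cc2O1 | intermediate
27 | 2,3-epoxide, oxygen anti to the C4 aryl group (not isolated) | O1[C@@H]2[C@@H](c4c(OCc9ccccc9)cc5c(c4OCc9ccccc9)C[C@@H](O[Si](C)(C)C(C)(C)C)[C@@H](c4ccc(OCc9ccccc9)c(OCc9ccccc9)c4)O5)c3c(OCc9ccccc9)cc(OCc9ccccc9)cc3O[C@]12c1ccc(OCc9ccccc9)c(OCc9ccccc9)c1 | intermediate
28 | tetra-O-benzylepicatechin-(4β→6)-3-O-TBS-tetra-O-benzylepicatechin | O[C@@H]1[C@@H](c2c(OCc9ccccc9)cc3c(c2OCc9ccccc9)C[C@@H](O[Si](C)(C)C(C)(C)C)[C@@H](c2ccc(OCc9ccccc9)c(OCc9ccccc9)c2)O3)c2c(OCc9ccccc9)cc(OCc9ccccc9)cc2O[C@@H]1c1ccc(OCc9ccccc9)c(OCc9ccccc9)c1 | intermediate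
29 | octa-O-benzyl-epicatechin-(4β→6)-epicatechin | O[C@@H]1[C@@H](c2c(OCc9ccccc9)cc3c(c2OCc9ccccc9)C[C@@H](O)[C@@H](c2ccc(OCc9ccccc9)c(OCc9ccccc9)c2)O3)c2c(OCc9ccccc9)cc(OCc9ccccc9)cc2O[C@@H]1c1ccc(OCc9ccccc9)c(OCc9ccccc9)c1 | intermediate
30 | 4β-(2-ethoxyethoxy) derivative of 29 (lower unit) | O[C@@H]1[C@@H](c2c(OCc9ccccc9)cc3c(c2OCc9ccccc9)[C@H](OCCOCC)[C@@H](O)[C@@H](c2ccc(OCc9ccccc9)c(OCc9ccccc9)c2)O3)c2c(OCc9ccccc9)cc(OCc9ccccc9)cc2O[C@@H]1c1ccc(OCc9ccccc9)c(OCc9ccccc9)c1 | intermediate
31 | 3,4,5-tris(benzyloxy)benzoic acid | OC(=O)c1cc(OCc9ccccc9)c(OCc9ccccc9)c(OCc9ccccc9)c1 | starting material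
32 | digalloylated 4-alkoxy dimer | O=C(O[C@@H]1[C@@H](c2c(OCc9ccccc9)cc3c(c2OCc9ccccc9)[C@H](OCCOCC)[C@@H](OC(=O)c2cc(OCc9ccccc9)c(OCc9ccccc9)c(OCc9ccccc9)c2)[C@@H](c2ccc(OCc9ccccc9)c(OCc9ccccc9)c2)O3)c2c(OCc9ccccc9)cc(OCc9ccccc9)cc2O[C@@H]1c1ccc(OCc9ccccc9)c(OCc9ccccc9)c1)c1cc(OCc9ccccc9)c(OCc9ccccc9)c(OCc9ccccc9)c1 | intermediate
33 | (+)-catechin | Oc1cc(O)c2c(c1)O[C@H](c1ccc(O)c(O)c1)[C@@H](O)C2 | starting material
34 | 5,7,3',4'-tetra-O-benzyl-(+)-catechin | O(Cc9ccccc9)c1cc(OCc9ccccc9)c2c(c1)O[C@H](c1ccc(OCc9ccccc9)c(OCc9ccccc9)c1)[C@@H](O)C2 | intermediate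
35 | octadeca-O-benzyl trimer | O=C(O[C@@H]1[C@@H](c2c(OCc9ccccc9)cc3c(c2OCc9ccccc9)[C@H](c2c(OCc9ccccc9)cc(OCc9ccccc9)c4c2O[C@H](c2ccc(OCc9ccccc9)c(OCc9ccccc9)c2)[C@@H](O)C4)[C@@H](OC(=O)c2cc(OCc9ccccc9)c(OCc9ccccc9)c(OCc9ccccc9)c2)[C@@H](c2ccc(OCc9ccccc9)c(OCc9ccccc9)c2)O3)c2c(OCc9ccccc9)cc(OCc9ccccc9)cc2O[C@@H]1c1ccc(OCc9ccccc9)c(OCc9ccccc9)c1)c1cc(OCc9ccccc9)c(OCc9ccccc9)c(OCc9ccccc9)c1 | intermediate
36 | target | O=C(O[C@@H]1[C@@H](c2c(O)cc3c(c2O)[C@H](c2c(O)cc(O)c4c2O[C@H](c2ccc(O)c(O)c2)[C@@H](O)C4)[C@@H](OC(=O)c2cc(O)c(O)c(O)c2)[C@@H](c2ccc(O)c(O)c2)O3)c2c(O)cc(O)cc2O[C@@H]1c1ccc(O)c(O)c1)c1cc(O)c(O)c(O)c1 | target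

**Step count**
Total steps: 25.
Longest linear sequence: 19 steps (steps 1–6, 11–15, 17–22, 24 and 25, from epicatechin).

**Steps most likely to fail**

Step 12. What may go wrong:
- The closure may stall, because the bond forms between a ring carbon flanked by two oxygens and an alkyne carbon bearing a di-ortho-substituted aryl ring.
- Long exposure to the cationic catalyst may cause loss or migration of the MOM group or hydration of the alkyne.

The fallback keeps the O5 tether but uses an alkene and acid catalysis instead of an alkyne and a π-acid. It sets out from aldehyde 12 and phenol 9.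
- Doebner–Knoevenagel condensation of 12 with malonic acid (pyridine, piperidine) should give (E)-3-[2,4-bis(benzyloxy)-6-(methoxymethoxy)phenyl]acrylic acid F1.
- Steglich esterification of F1 with 9 should give the epicatechin 5-O-cinnamate F2.
- Sc(OTf)3 in CH2Cl2 at low temperature should trigger the known intramolecular Friedel–Crafts conjugate addition of aryl cinnamates to 4-aryl-3,4-dihydrocoumarins. This is a 6-endo-trig closure with again only C6 in reach, and the trialkoxyphenyl group helps by stabilising the benzylic cation.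
- The cyclisation should give 18 beside the C4 epimer of the dihydrocoumarin F3. The two are diastereomers and are separated by chromatography.

The route is rejoined at 18, so steps 12 and 13 are bypassed.

Step 13. What may go wrong:
- Hydride transfer may be slow or poorly face-selective, because the perpendicular 4-aryl ring holds one ortho substituent over each face of the coumarin alkene.
- Forcing conditions may lead to over-reduction of the lactone.

The fallback replaces catalyst control by a sterically undemanding electron-transfer reduction followed by separation of diastereomers. It sets out from 17.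
- Magnesium in methanol should reduce the β,β-diarylacrylate and methanolyse the lactone.
- This should give the methyl 3,3-diarylpropanoate of required configuration F4 and the epimeric methyl 3,3-diarylpropanoate F5. They differ only at the new methine and are separable because the middle unit is enantiopure.
- F4 is treated with MeNH(OMe)·HCl and i-PrMgCl as in step 14.

The route is rejoined at 19.

Step 19. What may go wrong:
- Hydride must enter C2 on the face that also carries the C4 aryl group, so facial selectivity may be poor.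
- The very labile 2-aryl epoxide may rearrange by a 1,2-hydride shift before it is reduced.

The fallback reverses the roles at C2, so that ring B rather than hydride is delivered, and on the open face. It sets out from 20, with aryllithium 23.
- i-Bu2AlH at −78 °C should give the 3,3-diarylpropanal F6.
- PPTS in MeOH–toluene should remove the MOM group and close the cyclic methyl acetal (2-methoxy-4-arylchroman) F7.
- TMSOTf with i-Pr2NEt should eliminate methanol to give the 2-unsubstituted 4-aryl-4H-chromene F8.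
- DMDO should give, anti to the C4 aryl group, the 2,3-epoxychroman F9.
- Aryllithium 23 and Me2AlCl give the aryl(dimethyl)alane F10. It should open F9 by the known syn-selective organoaluminium opening of enol ether epoxides: aluminium binds the epoxide oxygen and hands the aryl group to C2 on the same face. Ring B then ends up cis to O3 and trans to the C4 aryl group.

The route is rejoined at 28.

**Further compounds**
F1 | step 12 | (E)-3-[2,4-bis(benzyloxy)-6-(methoxymethoxy)phenyl]acrylic acid | OC(=O)/C=C/c1c(OCOC)cc(OCc9ccccc9)cc1OCc9ccccc9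
F2 | step 12 | epicatechin 5-O-cinnamate | c1c(OCc9ccccc9)cc2c(c1OC(=O)/C=C/c1c(OCOC)cc(OCc9ccccc9)cc1OCc9ccccc9)C[C@@H](O[Si](C)(C)C(C)(C)C)[C@@H](c1ccc(OCc9ccccc9)c(OCc9ccccc9)c1)O2
F3 | step 12 | C4 epimer of the dihydrocoumarin | O=C1C[C@@H](c2c(OCOC)cc(OCc9ccccc9)cc2OCc9ccccc9)c2c(OCc9ccccc9)cc3c(c2O1)C[C@@H](O[Si](C)(C)C(C)(C)C)[C@@H](c2ccc(OCc9ccccc9)c(OCc9ccccc9)c2)O3
F4 | step 13 | methyl 3,3-diarylpropanoate of required configuration | COC(=O)C[C@H](c1c(OCOC)cc(OCc9ccccc9)cc1OCc9ccccc9)c1c(OCc9ccccc9)cc2c(c1O)C[C@@H](O[Si](C)(C)C(C)(C)C)[C@@H](c1ccc(OCc9ccccc9)c(OCc9ccccc9)c1)O2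
F5 | step 13 | epimeric methyl 3,3-diarylpropanoate | COC(=O)C[C@@H](c1c(OCOC)cc(OCc9ccccc9)cc1OCc9ccccc9)c1c(OCc9ccccc9)cc2c(c1O)C[C@@H](O[Si](C)(C)C(C)(C)C)[C@@H](c1ccc(OCc9ccccc9)c(OCc9ccccc9)c1)O2
F6 | step 19 | 3,3-diarylpropanal | O=CC[C@H](c1c(OCOC)cc(OCc9ccccc9)cc1OCc9ccccc9)c1c(OCc9ccccc9)cc2c(c1OCc9ccccc9)C[C@@H](O[Si](C)(C)C(C)(C)C)[C@@H](c1ccc(OCc9ccccc9)c(OCc9ccccc9)c1)O2
F7 | step 19 | cyclic methyl acetal (2-methoxy-4-arylchroman) | COC1C[C@@H](c2c(OCc9ccccc9)cc3c(c2OCc9ccccc9)C[C@@H](O[Si](C)(C)C(C)(C)C)[C@@H](c2ccc(OCc9ccccc9)c(OCc9ccccc9)c2)O3)c2c(OCc9ccccc9)cc(OCc9ccccc9)cc2O1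
F8 | step 19 | 2-unsubstituted 4-aryl-4H-chromene | C1=C[C@@H](c2c(OCc9ccccc9)cc3c(c2OCc9ccccc9)C[C@@H](O[Si](C)(C)C(C)(C)C)[C@@H](c2ccc(OCc9ccccc9)c(OCc9ccccc9)c2)O3)c2c(OCc9ccccc9)cc(OCc9ccccc9)cc2O1
F9 | step 19 | 2,3-epoxychroman | O1[C@@H]2[C@@H](c4c(OCc9ccccc9)cc5c(c4OCc9ccccc9)C[C@@H](O[Si](C)(C)C(C)(C)C)[C@@H](c4ccc(OCc9ccccc9)c(OCc9ccccc9)c4)O5)c3c(OCc9ccccc9)cc(OCc9ccccc9)cc3O[C@H]12
F10 | step 19 | aryl(dimethyl)alane | C[Al](C)c1ccc(OCc9ccccc9)c(OCc9ccccc9)c1
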